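# Proposed total synthesis of CNP0305801.1 (29)

## Analysis of the target

- Target 29 contains two chroman units that share one arene. The upper chroman (benzo ring A, pyran ring C) carries ring B (3-hydroxy-2,4-dimethoxyphenyl) at C3 and the central ring E at C4. Ring E is also the 3-aryl group of the lower chroman (benzo ring D, pyran ring F), bonded to lower C3 through E6.
- There are three stereocentres. Upper C3 (R) and C4 (S) are adjacent and trans on ring C. Lower C3 (R) is separated from this pair by ring E, so no relay of stereochemical information between the two sets can be relied on.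
- The sensitive groups are four free phenols on electron-rich rings, three aryl methyl ethers that must stay distinct from the hydroxyls, and the doubly benzylic C4–H.
- The main difficulty is ring E. It is a 1,2,4,6-tetrasubstituted arene with two different oxygens (methoxy at E2, hydroxyl at E4) and two ortho carbon substituents, of which E1 is flanked on both sides. Functionalising a preformed resorcinol would have to distinguish two nearly equivalent oxygens and two nearly equivalent ring positions.
- Every bond made at E1 or at upper C4 is made at a crowded site.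
- The strategy rests on the pattern of ring E: methoxy at E2 and hydroxyl at E4 meta to each other, hydrogen at E3 and E5, carbon at E1 and E6. This is the pattern left when a 1,1-dimethoxy-3-silyloxybutadiene adds to an ynone and the adduct aromatises. The ynone carbonyl ends on E1 and the alkyne substituent on E6.
- Building ring E this way lets the lower chroman be completed first, with its stereocentre, and leaves a benzophenone from which ring C is closed last.

## Retrosynthetic reasoning

**29 to 28.** The four phenols are masked as benzyl ethers, so the last step is a single hydrogenolysis. Nothing else in 28 is reducible under those conditions.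

**28 to 27, then to 20 and 25.** The C2 hydroxyl of lactol 27 is removed by ionic reduction. Ring C of 27 is cut at C3–C4 and O1–C2. This leads to the ortho-quinone methide 26, formed from benzhydrol 20, and to the arylacetaldehyde 25 that carries ring B. The cut is made here because the crowded ring E is already on the methide carbon and the two upper stereocentres can be set together by an amine catalyst. The forward reaction must add the enamine of 25 to the methide carbon with control of both new centres and close the hemiacetal.

**20 to 19, 18 and 17.** These are adjustments of oxidation level and protection. Benzhydrol 20 comes from ketone 19 by hydride reduction. The ring A ortho hydroxyl of 19 is released from the methoxymethyl ether 18 by acid. The E4 benzyl ether of 18 comes from phenol 17. An acetal is used on the ring A ortho oxygen, and not a benzyl ether, because ring E also has a methoxy group ortho to the same ketone and a chelation-controlled dealkylation would have to choose between them. The E4 oxygen is capped so that a quinone methide can form only through ring A.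

**17 to 11 and 14.** Ring E is cut at E1–E2 and E5–E6, which gives ynone 11 and diene 14. This is the central disconnection. It removes the need to differentiate oxygens on a preformed ring, it forms the crowded benzophenone without a coupling at a hindered position, and it uses a fragment that already holds rings D and F and lower C3. The forward reaction must deliver the regiochemistry with methoxy ortho and hydroxyl para to the ketone, and must not disturb the propargylic stereocentre.

**11 to 10, then to 7 and 8.** The ketone–alkyne bond is cut. Alkyne 7, as its lithium acetylide 9, adds to aldehyde 8 to give alcohol 10, which is oxidised under neutral conditions to 11. This is the shortest reliable ynone synthesis and avoids base at the ynone stage.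

**7 to 6, 4 and 3.** The alkyne carbon–carbon bond at lower C3 is traced to the carbon–boron bond of boronic ester 4, through bromoalkene 6 and the boronate complex 5. The migration from boron to carbon is stereoretentive. Ester 4 comes from chromene 3 by copper-catalysed enantioselective boron–hydrogen addition, which places boron at C3 of the styrenic alkene. This is where the lower stereocentre is created, catalytically and early.

**3 and 8 to 2, then to 1.** Both the chromene and the ring A aldehyde come from monobenzyl ether 2, made by selective alkylation of 1. Chromene 3 forms from 2 by phenoxide addition to a vinylphosphonium salt followed by intramolecular olefination. Aldehyde 8 forms from 2 by acetal protection.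

**14 to 13 and 12.** The diene is the silyl enol ether of the β,β-dimethoxy enone 13, which comes from C-acylation of ketene acetal 12.

**25 to 24, 23, 22 and 21.** The acetaldehyde carbon is added by a one-carbon olefination of aldehyde 23 to enol ether 24 and hydrolysis. Aldehyde 23 comes from formylation of ether 22 at the position ortho and para to its two methoxy groups, and 22 from benzylation of 21.

## Alternatives that were turned down

**Alternative 1: aryne acyl-alkylation.**
- Disconnection: the E1–C(=O) and E6–CH2 bonds are cut together, giving the silyl aryl triflate A2 and the β-ketoester A4.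
- Forward key step: fluoride converts A2 into aryne A3. The enolate carbon of A4 adds to the aryne carbon remote from the methoxy group, the aryl anion attacks the ketone, and the four-membered alkoxide fragments. The product is the ortho-acyl arylacetate A1, with the ring A ketone on E1 and an ester-bearing CH2 (the future lower C3) on E6.
- For it: the step is mild and convergent, and the regiochemistry follows from the known bias of 3-alkoxy arynes. Steric bulk in the partners matters less than in the cycloaddition of a hindered ynone. On this point it is the stronger plan.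
- Against it: A2 needs a resorcinol in which methoxy and benzyloxy are already distinguished and in which silyl and triflate sit on the correct pair of neighbouring positions, so the differentiation problem returns in the precursor. A1 has ring E but not the lower chroman. C-benzylation with a ring D benzyl halide, reduction and ring closure are still needed, and lower C3 must be set by an auxiliary-controlled enolate alkylation next to a di-ortho-substituted arene.
- Comparison: the chosen route is shorter after the ring-forming step and enters it with rings D and F and the lower stereocentre complete. It gives up the insensitivity of aryne chemistry to steric bulk.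

**Alternative 2: cationic closure of ring C at C4–C4a.**
- Disconnection: the C4–C4a bond is cut. The precursor is carbinol A6, in which C4 carries ring E and a hydroxyl, C3 carries ring B, and C2 is bonded through oxygen to the 3-benzyloxyphenyl group that becomes ring A.
- Forward key step: acid ionises the carbinol, and the ring A carbon para to the benzyloxy group and ortho to the ether oxygen attacks the cation. The product is the tetra-O-benzyl ether A5, the same compound as 28.
- For it: the cation is strongly stabilised by the E2 methoxy and E4 benzyloxy groups, and a cation tolerates crowding at C4 better than a bimolecular addition. The C4 configuration follows from C3 by attack anti to ring B, so the trans relationship needs no catalyst. On diastereocontrol at C4 this plan is at least as good as the chosen one.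
- Against it: C3 must be made beforehand in an open chain, most naturally through an α-aryl ketone that epimerises readily. The cation has a tertiary benzylic hydrogen next to it, so proton loss to a stilbene or a 1,2-shift of ring B through a phenonium ion can destroy or scramble C3. Ring A can also react between its two oxygens. The plan says nothing about ring E, which must be built with the lower isoflavan in any case.
- Comparison: as an endgame it costs more steps (ether formation, installation of ring B, carbinol) than the chosen annulation, which forms C3–C4 and O1–C2 and sets both centres in one catalytic step. The chosen plan pays with a bimolecular addition at a crowded methide carbon.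

**Alternative 3: oxygen insertion into a 3-arylindanone.**
- Disconnection: O1 is removed from ring C, giving the 3-arylindan-1-one A8, whose benzo ring is ring A and whose C3 carries ring E with the lower isoflavan.
- Forward key step: a peracid inserts oxygen between the ring A carbon and the ketone carbon. Migration of the aryl carbon gives the six-membered lactone A7, with C8a–O1 and O1–C2 newly formed.
- For it: the migration proceeds with retention and does not touch C4, so that centre can be set early by a conjugate addition. No ring A phenol has to be protected and released to make the C8a–O1 bond. In these respects it is stronger than the chosen route.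
- Against it: the migrating carbon is meta to the benzyloxy group and has no donor ortho or para, so migration of the CH2 group to the isomeric lactone competes. A peracid in the presence of three electron-rich arenes invites ring oxidation. The indanone itself needs a conjugate addition involving the di-ortho-substituted ring E. A7 still lacks ring B, which would need a lactone α-arylation with an ortho-alkoxy aryl halide and then removal of the lactone carbonyl.
- Comparison: the endgame is longer and has an oxidation of uncertain chemoselectivity at its centre. The chosen route uses no oxidant after the ynone stage and closes ring C with ring B already on the incoming carbon.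

Key step: step 11

Assumption: the sense of induction of the CuCl/(S,S)-QuinoxP* borylation (step 3) and of the (R)-prolinol catalyst (step 19) is assigned by analogy with the accepted models; both are available in either enantiomeric form, so an opposite sense would be corrected by taking the antipode without changing the route.

## Route

Step 1
Reactants: 1 2,4-dihydroxybenzaldehyde
Product: 2 4-(benzyloxy)-2-hydroxybenzaldehyde
Conditions: BnBr (1.05 equiv), NaHCO3, KI (cat.), MeCN, 80 °C
Reagents that add atoms: benzyl bromide, BrCc1ccccc1
Why: Williamson etherification; the 2-hydroxyl is held in a hydrogen bond to the aldehyde and the 4-hydroxyl is the more acidic one, so a weak base should alkylate only the 4-position.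

Step 2
Reactants: 2 4-(benzyloxy)-2-hydroxybenzaldehyde
Product: 3 7-(benzyloxy)-2H-chromene
Conditions: NaH (1.1 equiv), THF/DMF, 0 °C; CH2=CHPPh3Br, 0 → 65 °C
Reagents that add atoms: vinyltriphenylphosphonium bromide, C=C[P+](c1ccccc1)(c1ccccc1)c1ccccc1.[Br-]
Why: Schweizer chromene synthesis; the phenoxide adds to the vinylphosphonium salt and the resulting ylide closes onto the aldehyde by intramolecular Wittig olefination, which gives the C3=C4 alkene and C2 in one operation.

Step 3
Reactants: 3 7-(benzyloxy)-2H-chromene
Product: 4 2-[(3S)-7-(benzyloxy)chroman-3-yl]-4,4,5,5-tetramethyl-1,3,2-dioxaborolane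
Conditions: B2pin2 (1.1 equiv), CuCl (5 mol %), (S,S)-QuinoxP* (5.5 mol %), NaOtBu (10 mol %), MeOH (2 equiv), THF, 0 °C → rt
Reagents that add atoms: bis(pinacolato)diboron, CC1(C)OB(OC1(C)C)B1OC(C)(C)C(C)(C)O1
Why: Copper-catalysed enantioselective protoboration of a cyclic styrene; the copper boryl adds with boron at C3 and copper at the benzylic C4, and methanol protonates the C–Cu bond. The chiral bisphosphine selects the alkene face and so sets lower C3; the (3S)-boronate has the spatial arrangement that becomes (3R) once carbon replaces boron.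

Step 4
Reactants: 4 2-[(3S)-7-(benzyloxy)chroman-3-yl]-4,4,5,5-tetramethyl-1,3,2-dioxaborolane
Product: 6 (3S)-7-(benzyloxy)-3-(1-bromovinyl)chroman, via lithium vinylboronate complex 5 (not isolated)
Conditions: CH2=CHBr (3 equiv), LiN(iPr)2 (2 equiv, added to the mixture), THF, −78 °C; I2, MeOH, −78 °C; NaOMe, −78 °C → rt
Reagents that add atoms: vinyl bromide, C=CBr
Why: Zweifel olefination with an α-lithiated vinyl halide; iodination of the alkene in complex 5 triggers migration of the chromanyl group from boron to carbon with retention, and methoxide induces anti elimination of boron and iodine. The descriptor stays S only because the bromovinyl group ranks first; the spatial arrangement is unchanged.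

Step 5
Reactants: 6 (3S)-7-(benzyloxy)-3-(1-bromovinyl)chroman
Product: 7 (3R)-7-(benzyloxy)-3-ethynylchroman
Conditions: Bu4NF·3H2O (3 equiv), DMF, 60 °C
Reagents that add atoms: none
Why: Fluoride-promoted dehydrobromination of a 2-bromoalk-1-ene to the terminal alkyne through the vinylic hydrogen anti to bromine; the conditions are too mild to deprotonate the adjacent stereocentre, and the change of descriptor to R is a matter of priority only.

Step 6
Reactants: 2 4-(benzyloxy)-2-hydroxybenzaldehyde
Product: 8 4-(benzyloxy)-2-(methoxymethoxy)benzaldehyde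
Conditions: MOMCl, iPr2NEt, CH2Cl2, 0 °C → rt
Reagents that add atoms: chloromethyl methyl ether, COCCl
Why: Acetal protection of the phenol; the methoxymethyl group is chosen because acid removes it later without touching benzyl or methyl ethers, so the ring A ortho oxygen can be released alone.

Step 7
Reactants: 7 (3R)-7-(benzyloxy)-3-ethynylchroman; 8 4-(benzyloxy)-2-(methoxymethoxy)benzaldehyde
Product: 10 1-[4-(benzyloxy)-2-(methoxymethoxy)phenyl]-3-[(3R)-7-(benzyloxy)chroman-3-yl]prop-2-yn-1-ol (both carbinol epimers), via lithium chromanylacetylide 9 (not isolated)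
Conditions: nBuLi (1.05 equiv), THF, −78 °C; then 8, −78 → 0 °C; aq. NH4Cl
Reagents that add atoms: none
Why: Addition of a lithium acetylide to an aryl aldehyde; only the acetylenic hydrogen is acidic enough for nBuLi at −78 °C, and the carbinol configuration is irrelevant because the next step oxidises it.

Step 8
Reactants: 10 1-[4-(benzyloxy)-2-(methoxymethoxy)phenyl]-3-[(3R)-7-(benzyloxy)chroman-3-yl]prop-2-yn-1-ol
Product: 11 1-[4-(benzyloxy)-2-(methoxymethoxy)phenyl]-3-[(3R)-7-(benzyloxy)chroman-3-yl]prop-2-yn-1-one
Conditions: MnO2 (activated, excess), CH2Cl2, rt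
Reagents that add atoms: none
Why: MnO2 oxidation of a benzylic and propargylic alcohol under neutral conditions, so the propargylic C–H γ to the new ketone never meets a base that could isomerise the ynone to an allenone.

Step 9
Reactants: 12 1,1-dimethoxyethene
Product: 13 4,4-dimethoxybut-3-en-2-one
Conditions: AcCl (1 equiv), 12 (2 equiv), Et2O, 0 °C → rt
Reagents that add atoms: acetyl chloride, CC(Cl)=O
Why: C-acylation of a ketene acetal by an acid chloride; the second equivalent of 12 takes up the hydrogen chloride, so no amine is present that could convert the acid chloride to ketene.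

Step 10
Reactants: 13 4,4-dimethoxybut-3-en-2-one
Product: 14 1,1-dimethoxy-3-(trimethylsilyloxy)buta-1,3-diene
Conditions: Me3SiOTf, Et3N, Et2O, 0 °C; distillation
Reagents that add atoms: trimethylsilyl trifluoromethanesulfonate, C[Si](C)(C)OS(=O)(=O)C(F)(F)F
Why: Soft enolisation and O-silylation of the methyl ketone, whose methyl group is the only enolisable position; distillation frees the diene of amine before it meets the ynone.

Step 11
Reactants: 11 1-[4-(benzyloxy)-2-(methoxymethoxy)phenyl]-3-[(3R)-7-(benzyloxy)chroman-3-yl]prop-2-yn-1-one; 14 1,1-dimethoxy-3-(trimethylsilyloxy)buta-1,3-diene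
Product: 17 [4-(benzyloxy)-2-(methoxymethoxy)phenyl]{2-[(3R)-7-(benzyloxy)chroman-3-yl]-4-hydroxy-6-methoxyphenyl}methanone, via cyclohexadiene cycloadduct 15 (not isolated), via aryl trimethylsilyl ether 16 (not isolated)
Conditions: 14 (3 equiv), toluene, 110 °C, sealed tube; then K2CO3 (cat.), MeOH, rt
Reagents that add atoms: none
Why: Thermal [4+2] cycloaddition of an electron-rich 1,1-dialkoxy-3-silyloxybutadiene to an acetylenic ketone followed by aromatisation, the established route from alkynones and alkynoates to 6-substituted 4-hydroxy-2-methoxyaryl carbonyl compounds. The largest HOMO coefficient of the diene lies on its CH2 terminus and the largest LUMO coefficient of the ynone on the carbon β to the carbonyl, so the more advanced bond is CH2–Cβ (E5–E6) and the acetal carbon then bonds to Cα (E1–E2). Ring E is closed by the cycloaddition itself; in the stepwise limit the allenolate carbon collapses onto the dialkoxycarbenium carbon in a 6-exo-trig closure. Adduct 15 is a cyclohexa-1,4-diene that aromatises by 1,4-elimination of methanol from the acetal carbon and the ring CH2, and methanolysis of silyl ether 16 frees the E4 hydroxyl. No stereocentre is formed; the lower C3 centre is propargylic and γ to the ketone, and it is safe because the medium contains no base that could isomerise the ynone. The selectivity required is regiochemical, methoxy ortho and hydroxyl para to the ketone, and the polarity match of the two partners secures it. The product has E2 methoxy and E4 hydroxyl already differentiated, and the di-ortho-substituted benzophenone arises without any coupling at a hindered position. The risk is rate, because the β-carbon bears a secondary alkyl group and the carbonyl is attenuated by an electron-rich aryl group; hence the excess of diene and the sealed-tube temperature.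

Step 12
Reactants: 17 [4-(benzyloxy)-2-(methoxymethoxy)phenyl]{2-[(3R)-7-(benzyloxy)chroman-3-yl]-4-hydroxy-6-methoxyphenyl}methanone
Product: 18 [4-(benzyloxy)-2-(methoxymethoxy)phenyl]{4-(benzyloxy)-2-[(3R)-7-(benzyloxy)chroman-3-yl]-6-methoxyphenyl}methanone
Conditions: BnBr, K2CO3, DMF, rt
Reagents that add atoms: benzyl bromide, BrCc1ccccc1
Why: Williamson etherification of a phenol para to a ketone; capping E4 ensures that a quinone methide can later form only through ring A.

Step 13
Reactants: 18 [4-(benzyloxy)-2-(methoxymethoxy)phenyl]{4-(benzyloxy)-2-[(3R)-7-(benzyloxy)chroman-3-yl]-6-methoxyphenyl}methanone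
Product: 19 [4-(benzyloxy)-2-hydroxyphenyl]{4-(benzyloxy)-2-[(3R)-7-(benzyloxy)chroman-3-yl]-6-methoxyphenyl}methanone
Conditions: 3 M aq. HCl, MeOH/THF, 50 °C
Reagents that add atoms: none
Why: Acid-catalysed cleavage of the aryl methoxymethyl acetal; benzyl and methyl ethers and the diaryl ketone are inert to these conditions.

Step 14
Reactants: 19 [4-(benzyloxy)-2-hydroxyphenyl]{4-(benzyloxy)-2-[(3R)-7-(benzyloxy)chroman-3-yl]-6-methoxyphenyl}methanone
Product: 20 5-(benzyloxy)-2-[{4-(benzyloxy)-2-[(3R)-7-(benzyloxy)chroman-3-yl]-6-methoxyphenyl}(hydroxy)methyl]phenol (both carbinol epimers)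
Conditions: LiAlH4 (2.5 equiv), THF, 0 °C → rt; aq. KNaC4H4O6 work-up, no acid
Reagents that add atoms: none
Why: Hydride reduction of a diaryl ketone; LiAlH4 is taken because the carbonyl is flanked by a di-ortho-substituted ring, and the carbinol configuration is irrelevant since it is lost in the quinone methide. The work-up is kept neutral because the electron-rich benzhydrol ionises easily.

Step 15
Reactants: 21 2,6-dimethoxyphenol
Product: 22 2-(benzyloxy)-1,3-dimethoxybenzene
Conditions: BnBr, K2CO3, DMF, 60 °C
Reagents that add atoms: benzyl bromide, BrCc1ccccc1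
Why: Williamson etherification of the hindered phenol.

Step 16
Reactants: 22 2-(benzyloxy)-1,3-dimethoxybenzene
Product: 23 3-(benzyloxy)-2,4-dimethoxybenzaldehyde
Conditions: POCl3, DMF, 0 → 70 °C; then ice-water
Reagents that add atoms: N,N-dimethylformamide, CN(C)C=O; water, O
Why: Vilsmeier–Haack formylation; position 4 is ortho to one methoxy group and para to the other, whereas the position para to the twisted benzyloxy group is meta to both, so substitution should follow the pattern of 1,2,3-trialkoxybenzenes.

Step 17
Reactants: 23 3-(benzyloxy)-2,4-dimethoxybenzaldehyde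
Product: 24 2-(benzyloxy)-1,3-dimethoxy-4-(2-methoxyvinyl)benzene (E/Z mixture)
Conditions: MeOCH2PPh3Cl, KOtBu, THF, 0 °C → rt
Reagents that add atoms: (methoxymethyl)triphenylphosphonium chloride, COC[P+](c1ccccc1)(c1ccccc1)c1ccccc1.[Cl-]
Why: Wittig olefination with a methoxymethylene ylide, the standard one-carbon homologation of an aryl aldehyde; the alkene geometry is irrelevant because the next step hydrolyses it.

Step 18
Reactants: 24 2-(benzyloxy)-1,3-dimethoxy-4-(2-methoxyvinyl)benzene
Product: 25 2-[3-(benzyloxy)-2,4-dimethoxyphenyl]acetaldehyde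
Conditions: 2 M aq. HCl, THF, 40 °C; used without storage
Reagents that add atoms: water, O
Why: Acid hydrolysis of the enol ether through protonation at the benzylic carbon and hydration of the oxocarbenium ion; the aldehyde is taken on at once because arylacetaldehydes self-condense on standing.

Step 19
Reactants: 20 5-(benzyloxy)-2-[{4-(benzyloxy)-2-[(3R)-7-(benzyloxy)chroman-3-yl]-6-methoxyphenyl}(hydroxy)methyl]phenol; 25 2-[3-(benzyloxy)-2,4-dimethoxyphenyl]acetaldehyde
Product: 27 (3R,4S)-7-(benzyloxy)-4-{4-(benzyloxy)-2-[(3R)-7-(benzyloxy)chroman-3-yl]-6-methoxyphenyl}-3-[3-(benzyloxy)-2,4-dimethoxyphenyl]chroman-2-ol (both C2 anomers), via ortho-quinone methide 26 (not isolated)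
Conditions: (R)-α,α-diphenylprolinol trimethylsilyl ether (20 mol %), PhCO2H (20 mol %), 25 (2 equiv), CH2Cl2, rt
Reagents that add atoms: none
Why: Aminocatalytic formal [4+2] annulation of an in situ ortho-quinone methide with an aldehyde; benzoic acid ionises 20 to 26, the E-enamine of 25 adds through its unshielded face to the methide carbon in a synclinal arrangement that gives the 3,4-trans relationship, and the phenoxide closes onto the iminium carbon before hydrolysis returns the catalyst. The (R)-catalyst is expected to set C3 as R and C4 as S, and C3, being enolisable through the catalyst, can drift only toward the more stable trans isomer. The ortho substituents of ring E lie above and below the methide plane and ring E can turn the small methoxy group toward either face, so the remote lower stereocentre should interfere little with catalyst control.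

Step 20
Reactants: 27 (3R,4S)-7-(benzyloxy)-4-{4-(benzyloxy)-2-[(3R)-7-(benzyloxy)chroman-3-yl]-6-methoxyphenyl}-3-[3-(benzyloxy)-2,4-dimethoxyphenyl]chroman-2-ol
Product: 28 (3R,4S)-7-(benzyloxy)-4-{4-(benzyloxy)-2-[(3R)-7-(benzyloxy)chroman-3-yl]-6-methoxyphenyl}-3-[3-(benzyloxy)-2,4-dimethoxyphenyl]chroman
Conditions: Et3SiH (5 equiv), BF3·OEt2, CH2Cl2, −78 → −20 °C
Reagents that add atoms: none
Why: Ionic hydrogenation of a lactol; the Lewis acid ionises C2 to the oxocarbenium ion and the silane delivers hydride. C2 becomes a methylene group and the stereocentres at C3 and C4 are not at the reacting carbon; low temperature and excess silane favour hydride capture over proton loss.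

Step 21
Reactants: 28 (3R,4S)-7-(benzyloxy)-4-{4-(benzyloxy)-2-[(3R)-7-(benzyloxy)chroman-3-yl]-6-methoxyphenyl}-3-[3-(benzyloxy)-2,4-dimethoxyphenyl]chroman
Product: 29 (3R,4S)-3-(3-hydroxy-2,4-dimethoxyphenyl)-4-{4-hydroxy-2-[(3R)-7-hydroxychroman-3-yl]-6-methoxyphenyl}chroman-7-ol
Conditions: H2 (1 atm), 10% Pd/C, EtOAc/MeOH, rt
Reagents that add atoms: none
Why: Hydrogenolysis of the four aryl benzyl ethers; the chroman C2–O bonds are not benzylic and the aryl–C4 bonds are carbon–carbon bonds, so nothing else should be cleaved.

## Compound list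

1 | 2,4-dihydroxybenzaldehyde | O=Cc1ccc(O)cc1O | starting material
2 | 4-(benzyloxy)-2-hydroxybenzaldehyde | O=Cc1ccc(OCc2ccccc2)cc1O | intermediate
3 | 7-(benzyloxy)-2H-chromene | C1=Cc2ccc(OCc3ccccc3)cc2OC1 | intermediate
4 | 2-[(3S)-7-(benzyloxy)chroman-3-yl]-4,4,5,5-tetramethyl-1,3,2-dioxaborolane | CC1(C)OB([C@@H]2COc3cc(OCc4ccccc4)ccc3C2)OC1(C)C | intermediate
5 | lithium (1-bromovinyl)[(3S)-7-(benzyloxy)chroman-3-yl](pinacolato)borate | [Li+].C=C(Br)[B-]1([C@@H]2COc3cc(OCc4ccccc4)ccc3C2)OC(C)(C)C(C)(C)O1 | intermediate (not isolated)
6 | (3S)-7-(benzyloxy)-3-(1-bromovinyl)chroman | C=C(Br)[C@@H]1COc2cc(OCc3ccccc3)ccc2C1 | intermediate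
7 | (3R)-7-(benzyloxy)-3-ethynylchroman | C#C[C@@H]1COc2cc(OCc3ccccc3)ccc2C1 | intermediate
8 | 4-(benzyloxy)-2-(methoxymethoxy)benzaldehyde | COCOc1cc(OCc2ccccc2)ccc1C=O | intermediate
9 | lithium [(3R)-7-(benzyloxy)chroman-3-yl]acetylide | [Li]C#C[C@@H]1COc2cc(OCc3ccccc3)ccc2C1 | intermediate (not isolated)
10 | 1-[4-(benzyloxy)-2-(methoxymethoxy)phenyl]-3-[(3R)-7-(benzyloxy)chroman-3-yl]prop-2-yn-1-ol, both carbinol epimers | COCOc1cc(OCc2ccccc2)ccc1C(O)C#C[C@@H]1COc2cc(OCc3ccccc3)ccc2C1 | intermediate
11 | 1-[4-(benzyloxy)-2-(methoxymethoxy)phenyl]-3-[(3R)-7-(benzyloxy)chroman-3-yl]prop-2-yn-1-one | COCOc1cc(OCc2ccccc2)ccc1C(=O)C#C[C@@H]1COc2cc(OCc3ccccc3)ccc2C1 | intermediate (key-step precursor)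
12 | 1,1-dimethoxyethene | C=C(OC)OC | starting material
13 | 4,4-dimethoxybut-3-en-2-one | CC(=O)C=C(OC)OC | intermediate
14 | 1,1-dimethoxy-3-(trimethylsilyloxy)buta-1,3-diene | COC(OC)=CC(=C)O[Si](C)(C)C | intermediate (key-step precursor)
15 | [4-(benzyloxy)-2-(methoxymethoxy)phenyl]{2-[(3R)-7-(benzyloxy)chroman-3-yl]-6,6-dimethoxy-4-(trimethylsilyloxy)cyclohexa-1,4-dien-1-yl}methanone | COCOc1cc(OCc2ccccc2)ccc1C(=O)C1=C([C@@H]2COc3cc(OCc4ccccc4)ccc3C2)CC(O[Si](C)(C)C)=CC1(OC)OC | intermediate (not isolated)
16 | [4-(benzyloxy)-2-(methoxymethoxy)phenyl]{2-[(3R)-7-(benzyloxy)chroman-3-yl]-6-methoxy-4-(trimethylsilyloxy)phenyl}methanone | COCOc1cc(OCc2ccccc2)ccc1C(=O)c1c(OC)cc(O[Si](C)(C)C)cc1[C@@H]1COc2cc(OCc3ccccc3)ccc2C1 | intermediate (not isolated)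
17 | [4-(benzyloxy)-2-(methoxymethoxy)phenyl]{2-[(3R)-7-(benzyloxy)chroman-3-yl]-4-hydroxy-6-methoxyphenyl}methanone | COCOc1cc(OCc2ccccc2)ccc1C(=O)c1c(OC)cc(O)cc1[C@@H]1COc2cc(OCc3ccccc3)ccc2C1 | intermediate (key-step product)
18 | [4-(benzyloxy)-2-(methoxymethoxy)phenyl]{4-(benzyloxy)-2-[(3R)-7-(benzyloxy)chroman-3-yl]-6-methoxyphenyl}methanone | COCOc1cc(OCc2ccccc2)ccc1C(=O)c1c(OC)cc(OCc2ccccc2)cc1[C@@H]1COc2cc(OCc3ccccc3)ccc2C1 | intermediate
19 | [4-(benzyloxy)-2-hydroxyphenyl]{4-(benzyloxy)-2-[(3R)-7-(benzyloxy)chroman-3-yl]-6-methoxyphenyl}methanone | Oc1cc(OCc2ccccc2)ccc1C(=O)c1c(OC)cc(OCc2ccccc2)cc1[C@@H]1COc2cc(OCc3ccccc3)ccc2C1 | intermediate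
20 | 5-(benzyloxy)-2-[{4-(benzyloxy)-2-[(3R)-7-(benzyloxy)chroman-3-yl]-6-methoxyphenyl}(hydroxy)methyl]phenol, both carbinol epimers | Oc1cc(OCc2ccccc2)ccc1C(O)c1c(OC)cc(OCc2ccccc2)cc1[C@@H]1COc2cc(OCc3ccccc3)ccc2C1 | intermediate
21 | 2,6-dimethoxyphenol | COc1cccc(OC)c1O | starting material
22 | 2-(benzyloxy)-1,3-dimethoxybenzene | COc1cccc(OC)c1OCc1ccccc1 | intermediate
23 | 3-(benzyloxy)-2,4-dimethoxybenzaldehyde | COc1ccc(C=O)c(OC)c1OCc1ccccc1 | intermediate
24 | 2-(benzyloxy)-1,3-dimethoxy-4-(2-methoxyvinyl)benzene, E/Z mixture | COC=Cc1ccc(OC)c(OCc2ccccc2)c1OC | intermediate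
25 | 2-[3-(benzyloxy)-2,4-dimethoxyphenyl]acetaldehyde | O=CCc1ccc(OC)c(OCc2ccccc2)c1OC | intermediate
26 | 3-(benzyloxy)-6-({4-(benzyloxy)-2-[(3R)-7-(benzyloxy)chroman-3-yl]-6-methoxyphenyl}methylidene)cyclohexa-2,4-dien-1-one | O=C1C=C(OCc2ccccc2)C=CC1=Cc1c(OC)cc(OCc2ccccc2)cc1[C@@H]1COc2cc(OCc3ccccc3)ccc2C1 | intermediate (not isolated)
27 | (3R,4S)-7-(benzyloxy)-4-{4-(benzyloxy)-2-[(3R)-7-(benzyloxy)chroman-3-yl]-6-methoxyphenyl}-3-[3-(benzyloxy)-2,4-dimethoxyphenyl]chroman-2-ol, both C2 anomers | COc1ccc([C@@H]2C(O)Oc3cc(OCc4ccccc4)ccc3[C@H]2c2c(OC)cc(OCc4ccccc4)cc2[C@@H]2COc3cc(OCc4ccccc4)ccc3C2)c(OC)c1OCc1ccccc1 | intermediate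
28 | (3R,4S)-7-(benzyloxy)-4-{4-(benzyloxy)-2-[(3R)-7-(benzyloxy)chroman-3-yl]-6-methoxyphenyl}-3-[3-(benzyloxy)-2,4-dimethoxyphenyl]chroman | COc1ccc([C@@H]2COc3cc(OCc4ccccc4)ccc3[C@H]2c2c(OC)cc(OCc4ccccc4)cc2[C@@H]2COc3cc(OCc4ccccc4)ccc3C2)c(OC)c1OCc1ccccc1 | intermediate
29 | (3R,4S)-3-(3-hydroxy-2,4-dimethoxyphenyl)-4-{4-hydroxy-2-[(3R)-7-hydroxychroman-3-yl]-6-methoxyphenyl}chroman-7-ol | COc1ccc([C@@H]2COc3cc(O)ccc3[C@H]2c2c(OC)cc(O)cc2[C@@H]2COc3cc(O)ccc3C2)c(OC)c1O | target

## Step count and least certain steps

Total: 21 steps. Longest linear sequence: 14 steps (1, 2, 3, 4, 5, 7, 8, 11, 12, 13, 14, 19, 20, 21).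

**Step 11 (key step).**
- What may go wrong: the cycloaddition may be slow, because the β-carbon of the ynone carries a secondary alkyl group and the carbonyl is deactivated by an electron-rich aryl ring. Prolonged heating then favours decomposition of the diene and isomerisation at the propargylic C–H, with erosion of the lower stereocentre.
- Fallback, from 7 back to the route at 20: the acetylide of 7 is trapped with methyl chloroformate to give methyl 3-[(3R)-7-(benzyloxy)chroman-3-yl]prop-2-ynoate F1. An alkynoate is the best-established dienophile for diene 14, and cycloaddition and aromatisation should give methyl 2-[(3R)-7-(benzyloxy)chroman-3-yl]-4-hydroxy-6-methoxybenzoate F2. Benzylation gives methyl 4-(benzyloxy)-2-[(3R)-7-(benzyloxy)chroman-3-yl]-6-methoxybenzoate F3. LiAlH4 reduction gives {4-(benzyloxy)-2-[(3R)-7-(benzyloxy)chroman-3-yl]-6-methoxyphenyl}methanol F4, and MnO2 oxidation gives 4-(benzyloxy)-2-[(3R)-7-(benzyloxy)chroman-3-yl]-6-methoxybenzaldehyde F5. Ortho-selective hydroxyalkylation of the bromomagnesium phenoxide of commercial 3-(benzyloxy)phenol (EtMgBr, toluene) with F5 then gives benzhydrol 20 directly, bypassing 17 to 19.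

**Step 19.**
- What may go wrong: addition to the methide carbon may be slow or poorly face-selective because the carbon is flanked by two ortho substituents. The arylacetaldehyde may self-condense, and the catalyst may be reversibly N-alkylated by the quinone methide.
- Fallback, from 20 and 24 back to the route at 28: a chiral phosphoric acid such as TRIP (the enantiomer that gives the (3R,4S)-acetal) generates the quinone methide from 20 and holds it by hydrogen bonding. Inverse-demand hetero-Diels–Alder addition of the (E)-enriched enol ether 24 forms C3–C4 and O1–C2 in one step. The product is (3R,4S)-7-(benzyloxy)-4-{4-(benzyloxy)-2-[(3R)-7-(benzyloxy)chroman-3-yl]-6-methoxyphenyl}-3-[3-(benzyloxy)-2,4-dimethoxyphenyl]-2-methoxychroman F6. Reduction of the acetal with Et3SiH and BF3·OEt2 leads to 28. Because lower C3 is fixed, any stereoisomers at C3 and C4 are diastereomers and can be removed by chromatography.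

**Step 3.**
- What may go wrong: enantioselectivity may be insufficient, or borocupration of the electron-rich styrenic alkene may be slow.
- Fallback, from 2 back to the route at 7 (it also replaces steps 4 and 5): condensation of 2 with acrolein (K2CO3, dioxane, reflux) gives 7-(benzyloxy)-2H-chromene-3-carbaldehyde F7. Reduction with NaBH4 and CeCl3 gives [7-(benzyloxy)-2H-chromen-3-yl]methanol F8. Asymmetric hydrogenation of this allylic alcohol with [Ir(cod)(L)][B(C6H3(CF3)2)4], where L is a chiral phosphino-oxazoline, gives [(3R)-7-(benzyloxy)chroman-3-yl]methanol F9. Buffered Dess–Martin oxidation gives (3S)-7-(benzyloxy)chroman-3-carbaldehyde F10. Homologation with lithiated (trimethylsilyl)diazomethane at −78 °C (Colvin rearrangement) gives alkyne 7 without exposing the aldehyde to an equilibrating base.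

**Step 14.**
- What may go wrong: the ortho-phenoxide may expel the aluminate to give a quinone methide that takes up a second hydride, which is over-reduction to the diarylmethane. The benzhydrol may also ionise and oligomerise on work-up.
- Fallback, from 18 back to the route at 27: the ketone is reduced with LiAlH4 while the ring A oxygen still bears its acetal, giving [4-(benzyloxy)-2-(methoxymethoxy)phenyl]{4-(benzyloxy)-2-[(3R)-7-(benzyloxy)chroman-3-yl]-6-methoxyphenyl}methanol F11. No quinone methide can form from F11. Sodium p-toluenesulfinate and aqueous HCl in THF/MeOH then trap the benzhydryl cation as the sulfone and cleave the acetal, giving 5-(benzyloxy)-2-[{4-(benzyloxy)-2-[(3R)-7-(benzyloxy)chroman-3-yl]-6-methoxyphenyl}(tosyl)methyl]phenol F12, a stable quinone methide precursor. In the annulation, aqueous NaHCO3 replaces benzoic acid, sulfinate is expelled to give 26, and 27 forms as in step 19.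

**Step 20.**
- What may go wrong: the oxocarbenium ion at C2 may lose the C3 proton, which is acidified by ring B. The resulting 4H-chromene would erode the C3 configuration before hydride arrives.
- Fallback, from 27 back to the route at 28: NaBH4 reduces the open hydroxy-aldehyde form of 27 to (2R,3S)-3-[4-(benzyloxy)-2-hydroxyphenyl]-3-{4-(benzyloxy)-2-[(3R)-7-(benzyloxy)chroman-3-yl]-6-methoxyphenyl}-2-[3-(benzyloxy)-2,4-dimethoxyphenyl]propan-1-ol F13. Mitsunobu cyclisation (PPh3, DIAD) of the phenol onto the primary alcohol closes ring C to 28 without a cation at C2.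

## Further compounds

F1 | step 11 | methyl 3-[(3R)-7-(benzyloxy)chroman-3-yl]prop-2-ynoate | COC(=O)C#C[C@@H]1COc2cc(OCc3ccccc3)ccc2C1
F2 | step 11 | methyl 2-[(3R)-7-(benzyloxy)chroman-3-yl]-4-hydroxy-6-methoxybenzoate | COC(=O)c1c(OC)cc(O)cc1[C@@H]1COc2cc(OCc3ccccc3)ccc2C1
F3 | step 11 | methyl 4-(benzyloxy)-2-[(3R)-7-(benzyloxy)chroman-3-yl]-6-methoxybenzoate | COC(=O)c1c(OC)cc(OCc2ccccc2)cc1[C@@H]1COc2cc(OCc3ccccc3)ccc2C1
F4 | step 11 | {4-(benzyloxy)-2-[(3R)-7-(benzyloxy)chroman-3-yl]-6-methoxyphenyl}methanol | OCc1c(OC)cc(OCc2ccccc2)cc1[C@@H]1COc2cc(OCc3ccccc3)ccc2C1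
F5 | step 11 | 4-(benzyloxy)-2-[(3R)-7-(benzyloxy)chroman-3-yl]-6-methoxybenzaldehyde | O=Cc1c(OC)cc(OCc2ccccc2)cc1[C@@H]1COc2cc(OCc3ccccc3)ccc2C1
F6 | step 19 | (3R,4S)-7-(benzyloxy)-4-{4-(benzyloxy)-2-[(3R)-7-(benzyloxy)chroman-3-yl]-6-methoxyphenyl}-3-[3-(benzyloxy)-2,4-dimethoxyphenyl]-2-methoxychroman, C2 epimers | COc1ccc([C@@H]2C(OC)Oc3cc(OCc4ccccc4)ccc3[C@H]2c2c(OC)cc(OCc4ccccc4)cc2[C@@H]2COc3cc(OCc4ccccc4)ccc3C2)c(OC)c1OCc1ccccc1
F7 | step 3 | 7-(benzyloxy)-2H-chromene-3-carbaldehyde | O=CC1=Cc2ccc(OCc3ccccc3)cc2OC1
F8 | step 3 | [7-(benzyloxy)-2H-chromen-3-yl]methanol | OCC1=Cc2ccc(OCc3ccccc3)cc2OC1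
F9 | step 3 | [(3R)-7-(benzyloxy)chroman-3-yl]methanol | OC[C@@H]1COc2cc(OCc3ccccc3)ccc2C1
F10 | step 3 | (3S)-7-(benzyloxy)chroman-3-carbaldehyde | O=C[C@@H]1COc2cc(OCc3ccccc3)ccc2C1
F11 | step 14 | [4-(benzyloxy)-2-(methoxymethoxy)phenyl]{4-(benzyloxy)-2-[(3R)-7-(benzyloxy)chroman-3-yl]-6-methoxyphenyl}methanol, both carbinol epimers | COCOc1cc(OCc2ccccc2)ccc1C(O)c1c(OC)cc(OCc2ccccc2)cc1[C@@H]1COc2cc(OCc3ccccc3)ccc2C1
F12 | step 14 | 5-(benzyloxy)-2-[{4-(benzyloxy)-2-[(3R)-7-(benzyloxy)chroman-3-yl]-6-methoxyphenyl}(tosyl)methyl]phenol, both epimers at the sulfonyl carbon | Cc1ccc(cc1)S(=O)(=O)C(c1ccc(OCc2ccccc2)cc1O)c1c(OC)cc(OCc2ccccc2)cc1[C@@H]1COc2cc(OCc3ccccc3)ccc2C1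
F13 | step 20 | (2R,3S)-3-[4-(benzyloxy)-2-hydroxyphenyl]-3-{4-(benzyloxy)-2-[(3R)-7-(benzyloxy)chroman-3-yl]-6-methoxyphenyl}-2-[3-(benzyloxy)-2,4-dimethoxyphenyl]propan-1-ol | COc1ccc([C@H](CO)[C@@H](c2ccc(OCc3ccccc3)cc2O)c2c(OC)cc(OCc3ccccc3)cc2[C@@H]2COc3cc(OCc4ccccc4)ccc3C2)c(OC)c1OCc1ccccc1
A1 | alternative 1 | ethyl 2-[2-(2,4-bis(benzyloxy)benzoyl)-5-(benzyloxy)-3-methoxyphenyl]acetate | CCOC(=O)Cc1cc(OCc2ccccc2)cc(OC)c1C(=O)c1ccc(OCc2ccccc2)cc1OCc1ccccc1
A2 | alternative 1 | 5-(benzyloxy)-3-methoxy-2-(trimethylsilyl)phenyl trifluoromethanesulfonate | COc1cc(OCc2ccccc2)cc(OS(=O)(=O)C(F)(F)F)c1[Si](C)(C)C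
A3 | alternative 1 | 5-(benzyloxy)-3-methoxybenzyne | COC1=CC(OCc2ccccc2)=CC#C1
A4 | alternative 1 | ethyl 3-[2,4-bis(benzyloxy)phenyl]-3-oxopropanoate | CCOC(=O)CC(=O)c1ccc(OCc2ccccc2)cc1OCc1ccccc1
A5 | alternative 2 | (3R,4S)-7-(benzyloxy)-4-{4-(benzyloxy)-2-[(3R)-7-(benzyloxy)chroman-3-yl]-6-methoxyphenyl}-3-[3-(benzyloxy)-2,4-dimethoxyphenyl]chroman (identical with 28) | COc1ccc([C@@H]2COc3cc(OCc4ccccc4)ccc3[C@H]2c2c(OC)cc(OCc4ccccc4)cc2[C@@H]2COc3cc(OCc4ccccc4)ccc3C2)c(OC)c1OCc1ccccc1
A6 | alternative 2 | (2R)-1-{4-(benzyloxy)-2-[(3R)-7-(benzyloxy)chroman-3-yl]-6-methoxyphenyl}-2-[3-(benzyloxy)-2,4-dimethoxyphenyl]-3-[3-(benzyloxy)phenoxy]propan-1-ol, both carbinol epimers | COc1ccc([C@H](COc2cccc(OCc3ccccc3)c2)C(O)c2c(OC)cc(OCc3ccccc3)cc2[C@@H]2COc3cc(OCc4ccccc4)ccc3C2)c(OC)c1OCc1ccccc1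
A7 | alternative 3 | (4S)-7-(benzyloxy)-4-{4-(benzyloxy)-2-[(3R)-7-(benzyloxy)chroman-3-yl]-6-methoxyphenyl}chroman-2-one | O=C1C[C@H](c2c(OC)cc(OCc3ccccc3)cc2[C@@H]2COc3cc(OCc4ccccc4)ccc3C2)c2ccc(OCc3ccccc3)cc2O1
A8 | alternative 3 | (3S)-6-(benzyloxy)-3-{4-(benzyloxy)-2-[(3R)-7-(benzyloxy)chroman-3-yl]-6-methoxyphenyl}indan-1-one | O=C1C[C@H](c2c(OC)cc(OCc3ccccc3)cc2[C@@H]2COc3cc(OCc4ccccc4)ccc3C2)c2ccc(OCc3ccccc3)cc12
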